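## Retrosynthetic overview

1. The heptatrienamide is cut at its C2′–C3′ bond: Stille coupling, after hydrostannylation of a C4 ethynyl group, joins an alkynyl enamide core to the bromodienamide of the aminocyclopentenone (itself made by N-acylation).
2. The enamide C2–N bond is cut: copper-catalysed vinylic amidation of a 2-iodoenone with the primary amide of the branched side chain.
3. Key disconnection, the C5–O bond: the cis-4,5-diol (both ring stereocentres) comes from a catalytic enantioselective desymmetrising boronate oxa-Michael "syn-hydration" of achiral 4-ethynyl-p-quinol, made from 1,4-benzoquinone and ethynylmagnesium bromide.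
4. Side chain: Wittig amide olefination of an aldehyde whose two methyl stereocentres come from two zirconium-catalysed carboaluminations starting at hex-1-ene.
5. Rings: no carbocycle is built (six-membered ring from benzoquinone, five-membered ring from cyclopentane-1,3-dione); the only ring formed is the transient dioxaborolane of the key step.

Assumption: ring numbering is C1 (ketone), C2 (N-bearing), C3, C4 (tertiary carbinol), C5 (secondary carbinol), C6; both enantiomers of bis(1-neomenthylindenyl)zirconium dichloride and glutaconaldehyde potassium salt are bought.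

## Route

Step 1
Reactants: 1 hex-1-ene
Product: 3 (4S)-4-methyloct-1-ene, via dimethyl[(2S)-2-methylhexyl]alumane 2 (not isolated)
Conditions: Me3Al (2 equiv), (+)-bis(1-neomenthylindenyl)zirconium dichloride (4 mol %), methylaluminoxane (MeAlO)n, CH2Cl2, 0 °C → rt; evaporate; Zn(OTf)2, DMF, 70 °C; then vinyl bromide (4 equiv), PdCl2(DPEphos) (3 mol %; DPEphos = bis[2-(diphenylphosphino)phenyl] ether), i-Bu2AlH (6 mol %), rt
Reagents that add atoms: trimethylaluminium C[Al](C)C; vinyl bromide C=CBr
Why: Zirconium-catalysed asymmetric carboalumination (ZACA reaction) adds Me–Al across the terminal alkene with the chiral zirconocene choosing the alkene face (S, about 75–80% ee expected), and the primary alkylalane is then vinylated by a zinc-promoted palladium-catalysed Negishi-type coupling that does not touch the new stereocentre.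

Step 2
Reactants: 3 (4S)-4-methyloct-1-ene
Product: 5 (2R,4S)-2,4-dimethyloctan-1-ol, via dimethyl[(2R,4S)-2,4-dimethyloctyl]alumane 4 (not isolated)
Conditions: Me3Al (2 equiv), (−)-bis(1-neomenthylindenyl)zirconium dichloride (4 mol %), methylaluminoxane (MeAlO)n, CH2Cl2, 0 °C → rt; then O2, 0 °C → rt; aq HCl
Reagents that add atoms: trimethylaluminium C[Al](C)C; dioxygen O=O
Why: A second ZACA reaction with the enantiomeric zirconocene sets C2 under catalyst control and O2 oxidises the C–Al bond to the primary alcohol, so that the two multiplied catalyst-controlled events give the anti (2R,4S) isomer in about 96% ee at roughly 4:1 dr, the minor diastereomers being removed by chromatography here and by recrystallisation of amide 7.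

Step 3
Reactants: 5 (2R,4S)-2,4-dimethyloctan-1-ol
Product: 7 (2E,4R,6S)-4,6-dimethyldec-2-enamide, via (2R,4S)-2,4-dimethyloctanal 6 (not isolated)
Conditions: TEMPO (2,2,6,6-tetramethylpiperidin-1-oxyl, 10 mol %), PhI(OAc)2 (1.1 equiv), CH2Cl2, rt; then Ph3P=CHCONH2 (2.5 equiv), rt → 40 °C
Reagents that add atoms: 2-(triphenyl-λ5-phosphanylidene)acetamide NC(=O)C=P(c1ccccc1)(c1ccccc1)c1ccccc1
Why: The nitroxyl-catalysed oxidation gives the α-branched aldehyde under nearly neutral, non-epimerising conditions and the amide-stabilised ylide added to the same flask gives the (E)-enamide by Wittig olefination, so the sensitive aldehyde is never isolated.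

Step 4
Reactants: 8 1,4-benzoquinone
Product: 9 4-ethynyl-4-hydroxycyclohexa-2,5-dien-1-one
Conditions: HC≡CMgBr (1.0 equiv, 0.5 M in THF), THF, −78 °C, inverse addition; aq NH4Cl
Reagents that add atoms: ethynylmagnesium bromide C#C[Mg]Br
Why: 1,2-Addition of the alkynyl Grignard reagent to one quinone carbonyl at low temperature gives the p-quinol, the magnesium alkoxide of the mono-adduct resisting a second addition, and no stereocentre arises because the product has a mirror plane.

Step 5
Reactants: 9 4-ethynyl-4-hydroxycyclohexa-2,5-dien-1-one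
Product: 11 (4R,5R)-4-ethynyl-4,5-dihydroxycyclohex-2-en-1-one, via cyclic phenylboronate 10 (not isolated)
Conditions: PhB(OH)2 (1.2 equiv), N-[3,5-bis(trifluoromethyl)phenyl]-N′-(9-deoxy-epi-quinin-9-yl or 9-deoxy-epi-quinidin-9-yl)thiourea (10 mol %, the pseudo-enantiomer that gives the (4R,5R)-diol), 4 Å MS, toluene, 0 °C → rt; then pinacol (3 equiv), rt
Reagents that add atoms: phenylboronic acid OB(O)c1ccccc1
Why: Proposed new method: a catalytic enantioselective desymmetrising syn-hydration of a prochiral p-quinol, in which the tertiary hydroxyl of 9 condenses with PhB(OH)2 to a boronic hemiester whose B–OH oxygen, made nucleophilic by coordination of the catalyst's quinuclidine nitrogen to boron while the thiourea hydrogen-bonds the dienone carbonyl, adds intramolecularly (5-exo oxa-Michael) to one of the two enantiotopic enone β-carbons, so that the cis ring fusion of dioxaborolane 10 fixes the C4/C5 hydroxyls cis and the catalyst fixes the absolute configuration of both centres at once (the pseudo-enantiomer that leads to 11 is assigned from the first run), after which neutral transesterification with pinacol frees the diol without the alkaline peroxide that would epoxidise the enone; the closest known reaction types are the amine–thiourea-catalysed boronic acid hemiester (chiral hydroxide equivalent) oxa-Michael addition to acyclic γ-hydroxy enones and the organocatalytic desymmetrisation of cyclohexadienones by tethered oxygen nucleophiles, whereas enantiotopic-arm selection on a p-quinol by a boronate hemiester has not been shown.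

Step 6
Reactants: 11 (4R,5R)-4-ethynyl-4,5-dihydroxycyclohex-2-en-1-one
Product: 12 (4R,5R)-4-ethynyl-4,5-dihydroxy-2-iodocyclohex-2-en-1-one
Conditions: I2 (1.5 equiv), pyridine/CH2Cl2 (1:1), 0 °C → rt, dark
Reagents that add atoms: iodine II
Why: Baylis–Hillman-type α-iodination of the cyclic enone (conjugate addition of pyridine, iodination of the enolate, elimination) is specific for C2, and pyridine-buffered iodine is too weak an electrophile to attack the electron-poor terminal alkyne or to cyclise the homopropargylic hydroxyl onto it, so C4 and C5 are untouched.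

Step 7
Reactants: 12 (4R,5R)-4-ethynyl-4,5-dihydroxy-2-iodocyclohex-2-en-1-one; 7 (2E,4R,6S)-4,6-dimethyldec-2-enamide
Product: 13 (2E,4R,6S)-N-[(3R,4R)-3-ethynyl-3,4-dihydroxy-6-oxocyclohex-1-en-1-yl]-4,6-dimethyldec-2-enamide
Conditions: 7 (1.3 equiv), CuI (20 mol %), 3,4,7,8-tetramethyl-1,10-phenanthroline (40 mol %), K3PO4 (2 equiv), toluene/THF, 45 °C, Ar
Reagents that add atoms: none
Why: Goldberg-type copper-catalysed vinylic amidation, in which the phenanthroline-ligated monovalent copper amidate of 7 activates the very reactive α-iodoenone C–I bond and reductive elimination forms the C2–N enamide bond (N over O selectivity, a non-nucleophilic ligand so that no amine adds to the iodoenone, a mild heterogeneous base to spare the β-hydroxy ketone), with no stereocentre touched.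

Step 8
Reactants: 14 potassium (1E,3E)-5-oxopenta-1,3-dien-1-olate (glutaconaldehyde potassium salt)
Product: 15 (2E,4E)-5-bromopenta-2,4-dienal
Conditions: PPh3, Br2, CH2Cl2, 0 °C; add 14, 0 °C → rt; then I2 (cat.), rt
Reagents that add atoms: bromine BrBr
Why: The enolate oxygen is activated as an oxyphosphonium leaving group and replaced by bromide in a vinylogous addition–elimination (deoxybromination), and iodine-catalysed equilibration secures the thermodynamic (2E,4E) isomer.

Step 9
Reactants: 15 (2E,4E)-5-bromopenta-2,4-dienal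
Product: 16 (2E,4E)-5-bromopenta-2,4-dienoic acid
Conditions: NaClO2, NaH2PO4, 2-methylbut-2-ene, t-BuOH/H2O, 0 °C → rt
Reagents that add atoms: sodium chlorite [Na+].[O-]Cl=O
Why: Pinnick oxidation converts the conjugated aldehyde into the acid while 2-methylbut-2-ene scavenges hypochlorite, leaving the bromodiene geometry intact.

Step 10
Reactants: 17 cyclopentane-1,3-dione
Product: 18 2-(hydroxyimino)cyclopentane-1,3-dione
Conditions: NaNO2, 2 M aq HCl, 0–5 °C
Reagents that add atoms: sodium nitrite [Na+].[O-]N=O
Why: Electrophilic nitrosation of the strongly enolised 1,3-dione at C2 followed by tautomerisation gives the 2-oxime (classical isonitroso formation).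

Step 11
Reactants: 18 2-(hydroxyimino)cyclopentane-1,3-dione
Product: 19 2-amino-3-hydroxycyclopent-2-en-1-one hydrochloride
Conditions: H2 (3 atm), 10% Pd/C, HCl/EtOH, rt
Reagents that add atoms: hydrogen chloride Cl
Why: Catalytic hydrogenation of the oxime in acidic ethanol gives the 2-amino-1,3-dione, trapped as its hydrochloride (enol form) so that it cannot self-condense to a dihydropyrazine.

Step 12
Reactants: 16 (2E,4E)-5-bromopenta-2,4-dienoic acid; 19 2-amino-3-hydroxycyclopent-2-en-1-one hydrochloride
Product: 21 (2E,4E)-5-bromo-N-(2-hydroxy-5-oxocyclopent-1-en-1-yl)penta-2,4-dienamide, via (2E,4E)-5-bromopenta-2,4-dienoyl chloride 20 (not isolated)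
Conditions: (COCl)2, DMF (cat.), CH2Cl2, 0 °C → rt; evaporate; then 19, Et3N (2.2 equiv), THF/DMF, 0 °C → rt
Reagents that add atoms: none
Why: Acid chloride formation followed by N-acylation of the enaminone nitrogen (Schotten–Baumann-type amide coupling), any O-acyl enol ester formed first passing its acyl group to nitrogen, with the (2E,4E) geometry retained.

Step 13
Reactants: 13 (2E,4R,6S)-N-[(3R,4R)-3-ethynyl-3,4-dihydroxy-6-oxocyclohex-1-en-1-yl]-4,6-dimethyldec-2-enamide; 21 (2E,4E)-5-bromo-N-(2-hydroxy-5-oxocyclopent-1-en-1-yl)penta-2,4-dienamide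
Product: 23 (2E,4R,6S)-N-[(3S,4R)-3,4-dihydroxy-3-{(1E,3E,5E)-7-[(2-hydroxy-5-oxocyclopent-1-en-1-yl)amino]-7-oxohepta-1,3,5-trien-1-yl}-6-oxocyclohex-1-en-1-yl]-4,6-dimethyldec-2-enamide, via (E)-vinylstannane 22 (not isolated)
Conditions: PdCl2(PPh3)2 (5 mol %), Bu3SnH (1.15 equiv, slow addition), THF, 0 °C; then 21 (1.2 equiv), DMF, rt → 40 °C
Reagents that add atoms: none
Why: Palladium-catalysed syn-hydrostannylation of the hindered tertiary propargylic alcohol puts tin on the distal carbon to give the (E)-vinylstannane, which undergoes Stille coupling with the (E,E)-bromodiene with retention at both partners, so the all-E triene forms without touching any stereocentre (the C4 descriptor changes from R to S only because the substituent priorities change).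

## Compound list

1 | hex-1-ene | C=CCCCC | starting material
2 | dimethyl[(2S)-2-methylhexyl]alumane | CCCC[C@H](C)C[Al](C)C | intermediate
3 | (4S)-4-methyloct-1-ene | CCCC[C@H](C)CC=C | intermediate
4 | dimethyl[(2R,4S)-2,4-dimethyloctyl]alumane | CCCC[C@H](C)C[C@@H](C)C[Al](C)C | intermediate
5 | (2R,4S)-2,4-dimethyloctan-1-ol | CCCC[C@H](C)C[C@@H](C)CO | intermediate
6 | (2R,4S)-2,4-dimethyloctanal | CCCC[C@H](C)C[C@@H](C)C=O | intermediate
7 | (2E,4R,6S)-4,6-dimethyldec-2-enamide | CCCC[C@H](C)C[C@@H](C)/C=C/C(N)=O | intermediate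
8 | 1,4-benzoquinone | O=C1C=CC(=O)C=C1 | starting material
9 | 4-ethynyl-4-hydroxycyclohexa-2,5-dien-1-one | O=C1C=CC(O)(C#C)C=C1 | intermediate
10 | (3aR,7aR)-3a-ethynyl-2-phenyl-7,7a-dihydro-1,3,2-benzodioxaborol-6(3aH)-one (cyclic phenylboronate of diol 11, cis-fused) | O=C1C=C[C@]2(C#C)OB(c3ccccc3)O[C@@H]2C1 | intermediate
11 | (4R,5R)-4-ethynyl-4,5-dihydroxycyclohex-2-en-1-one (cis-diol) | O=C1C=C[C@@](O)(C#C)[C@H](O)C1 | intermediate
12 | (4R,5R)-4-ethynyl-4,5-dihydroxy-2-iodocyclohex-2-en-1-one | O=C1C(I)=C[C@@](O)(C#C)[C@H](O)C1 | intermediate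
13 | (2E,4R,6S)-N-[(3R,4R)-3-ethynyl-3,4-dihydroxy-6-oxocyclohex-1-en-1-yl]-4,6-dimethyldec-2-enamide | CCCC[C@H](C)C[C@@H](C)/C=C/C(=O)NC1=C[C@@](O)(C#C)[C@H](O)CC1=O | intermediate
14 | potassium (1E,3E)-5-oxopenta-1,3-dien-1-olate | [K+].[O-]/C=C/C=C/C=O | starting material
15 | (2E,4E)-5-bromopenta-2,4-dienal | O=C/C=C/C=C/Br | intermediate
16 | (2E,4E)-5-bromopenta-2,4-dienoic acid | OC(=O)/C=C/C=C/Br | intermediate
17 | cyclopentane-1,3-dione | O=C1CCC(=O)C1 | starting material
18 | 2-(hydroxyimino)cyclopentane-1,3-dione | ON=C1C(=O)CCC1=O | intermediate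
19 | 2-amino-3-hydroxycyclopent-2-en-1-one hydrochloride | Cl.NC1=C(O)CCC1=O | intermediate
20 | (2E,4E)-5-bromopenta-2,4-dienoyl chloride | ClC(=O)/C=C/C=C/Br | intermediate
21 | (2E,4E)-5-bromo-N-(2-hydroxy-5-oxocyclopent-1-en-1-yl)penta-2,4-dienamide | O=C(/C=C/C=C/Br)NC1=C(O)CCC1=O | intermediate
22 | (2E,4R,6S)-N-{(3R,4R)-3,4-dihydroxy-6-oxo-3-[(E)-2-(tributylstannyl)ethenyl]cyclohex-1-en-1-yl}-4,6-dimethyldec-2-enamide | CCCC[C@H](C)C[C@@H](C)/C=C/C(=O)NC1=C[C@@](O)(/C=C/[Sn](CCCC)(CCCC)CCCC)[C@H](O)CC1=O | intermediate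
23 | (2E,4R,6S)-N-[(3S,4R)-3,4-dihydroxy-3-{(1E,3E,5E)-7-[(2-hydroxy-5-oxocyclopent-1-en-1-yl)amino]-7-oxohepta-1,3,5-trien-1-yl}-6-oxocyclohex-1-en-1-yl]-4,6-dimethyldec-2-enamide | CCCC[C@H](C)C[C@@H](C)/C=C/C(=O)NC1=C[C@@](O)(/C=C/C=C/C=C/C(=O)NC2=C(O)CCC2=O)[C@H](O)CC1=O | target

## Step count and risks

Total step count: 13.
Longest linear sequence: 5 steps (hex-1-ene through steps 1, 2, 3, 7, 13; the quinone branch through steps 4, 5, 6, 7, 13 is equally long).

Three steps most likely to fail:

Step 5 (the proposed new step). The enantioselectivity of the boronate oxa-Michael on a dienone is unproven, and the addition may be reversible under the amine catalyst, which would erode ee. The fallback uses only known reactions and sets out from 9. Hydroxyl-directed Weitz–Scheffer epoxidation of one enone arm (t-BuOOH, cat. benzyltrimethylammonium hydroxide, THF, 0 °C) gives the racemic syn-epoxy quinol 5-ethynyl-5-hydroxy-7-oxabicyclo[4.1.0]hept-3-en-2-one (oxirane cis to the hydroxyl) F1. SmI2 (THF/MeOH, −90 °C) then cleaves the Cα–O bond of the α,β-epoxy ketone to the racemic cis-diol rac-4-ethynyl-4,5-dihydroxycyclohex-2-en-1-one F2. Preparative chromatography on a chiral stationary phase resolves it, and the (4R,5R) enantiomer is 11, where the route is rejoined at the cost of half the material.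

Step 7. The free alkynyl diol meets copper and base: possible failures are base-triggered loss of the C5 hydroxyl (retro-oxa-Michael back to a quinol), copper acetylide formation, and copper-promoted cyclisation of the homopropargylic hydroxyl onto the alkyne. The fallback sets out from 11. The diol is tied up as the acetonide (3aR,7aR)-3a-ethynyl-2,2-dimethyl-7,7a-dihydro-1,3-benzodioxol-6(3aH)-one F3 (2,2-dimethoxypropane, pyridinium p-toluenesulfonate, acetone). This is iodinated as in step 6 to the 2-iodoenone acetonide F4 and coupled with 7 under the same copper catalysis to the enamide acetonide F5. Warm 80% aqueous AcOH then frees the diol, and the route is rejoined at 13.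

Step 13. Risks are the regiochemistry of the hydrostannylation, tin hydride reduction of the enone, protodestannylation of 22 by the acidic enol of 21, and the sensitivity of the polyene. The fallback sets out from 13 and 21 and changes the bond-forming logic. Sonogashira coupling (PdCl2(PPh3)2, CuI, Et3N, DMF, rt) gives the dienyne (2E,4R,6S)-N-[(3R,4R)-3,4-dihydroxy-3-{(3E,5E)-7-[(2-hydroxy-5-oxocyclopent-1-en-1-yl)amino]-7-oxohepta-3,5-dien-1-yn-1-yl}-6-oxocyclohex-1-en-1-yl]-4,6-dimethyldec-2-enamide F6. Ruthenium-catalysed trans-hydrosilylation ([Cp*Ru(MeCN)3]PF6, (EtO)3SiH, CH2Cl2, 0 °C), directed to the distal alkyne carbon by the propargylic hydroxyl, gives the (Z)-vinylsilane (triethoxysilyl on C2′ of the chain) F7. Protodesilylation with AgF in wet THF/MeOH gives the (E)-alkene, rejoining the route at 23.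

Further compounds
F1 | step 5 | rac-5-ethynyl-5-hydroxy-7-oxabicyclo[4.1.0]hept-3-en-2-one, oxirane cis to the hydroxyl (racemate, both enantiomers written) | O=C1C=C[C@@](O)(C#C)[C@@H]2O[C@H]12.O=C1C=C[C@](O)(C#C)[C@H]2O[C@@H]12
F2 | step 5 | rac-(4R*,5R*)-4-ethynyl-4,5-dihydroxycyclohex-2-en-1-one (racemate, both enantiomers written) | O=C1C=C[C@@](O)(C#C)[C@H](O)C1.O=C1C=C[C@](O)(C#C)[C@@H](O)C1
F3 | step 7 | (3aR,7aR)-3a-ethynyl-2,2-dimethyl-7,7a-dihydro-1,3-benzodioxol-6(3aH)-one (acetonide of 11) | O=C1C=C[C@]2(C#C)OC(C)(C)O[C@@H]2C1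
F4 | step 7 | (3aR,7aR)-3a-ethynyl-5-iodo-2,2-dimethyl-7,7a-dihydro-1,3-benzodioxol-6(3aH)-one (acetonide of 12) | O=C1C(I)=C[C@]2(C#C)OC(C)(C)O[C@@H]2C1
F5 | step 7 | (2E,4R,6S)-N-[(3aR,7aR)-3a-ethynyl-2,2-dimethyl-6-oxo-3a,6,7,7a-tetrahydro-1,3-benzodioxol-5-yl]-4,6-dimethyldec-2-enamide (acetonide of 13) | CCCC[C@H](C)C[C@@H](C)/C=C/C(=O)NC1=C[C@]2(C#C)OC(C)(C)O[C@@H]2CC1=O
F6 | step 13 | (2E,4R,6S)-N-[(3R,4R)-3,4-dihydroxy-3-{(3E,5E)-7-[(2-hydroxy-5-oxocyclopent-1-en-1-yl)amino]-7-oxohepta-3,5-dien-1-yn-1-yl}-6-oxocyclohex-1-en-1-yl]-4,6-dimethyldec-2-enamide | CCCC[C@H](C)C[C@@H](C)/C=C/C(=O)NC1=C[C@@](O)(C#C/C=C/C=C/C(=O)NC2=C(O)CCC2=O)[C@H](O)CC1=O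
F7 | step 13 | (2E,4R,6S)-N-[(3R,4R)-3,4-dihydroxy-3-{(1Z,3E,5E)-7-[(2-hydroxy-5-oxocyclopent-1-en-1-yl)amino]-7-oxo-2-(triethoxysilyl)hepta-1,3,5-trien-1-yl}-6-oxocyclohex-1-en-1-yl]-4,6-dimethyldec-2-enamide | CCCC[C@H](C)C[C@@H](C)/C=C/C(=O)NC1=C[C@@](O)(/C=C(/C=C/C=C/C(=O)NC2=C(O)CCC2=O)[Si](OCC)(OCC)OCC)[C@H](O)CC1=O
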